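All runs were generated by integration on assumed constants; noise was put on by code.

Counted per catalyst charged, the dawn flask makes target at 3.95 min⁻¹ over its first 15.0 min but at 0.280 min⁻¹ between 30.0 min and 40.0 min, far slower, while 25.8% of the starting material still stands at the first of those readings. The flask asked about is this dawn run carried on to 2.0 h.

| flask | starting material | second substrate | coupling partner | precatalyst | temperature | remark | time |
|---|---|---|---|---|---|---|---|
| dawn | 0.096 M | 0.096 M | 0.125 M | 0.96 mM | 60 °C | the very flask that is asked about, followed so far |  |
| midnight | 0.096 M | 0.096 M | 0.19 M | 0.96 mM | 45 °C | run made earlier |  |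
| flask | 0.096 M | 0.0960 M | 0.125 M | 0.96 mM | 60 °C |  | 2.0 h |

- dawn (time / min: target / %, starting material / %): 15.0: 59.3, 41.6; 30.0: 73.4, 25.8; 40.0: 76.2, 23.1; 60.0: 78.9, 20.7; 80.0: 80.0, 20.2; 90.0: 79.3, 20.9
- midnight (time / min: target / %, starting material / %): 1.33: 2.6, 97.5; 3.00: 7.8, 91.1; 4.00: 12.6, 87.1; 5.00: 17.0, 82.3; 6.00: 22.3, 76.4; 8.00: 30.5, 69.0

(readings scatter by 0.5 percentage points)

- north-west: at 2.0 h add coupling partner, 50.0% of the amount charged, then wait 2.0 h
- east: at 2.0 h raise the temperature by 20 K, then wait 2.0 h
- south: change nothing and wait 2.0 h more
- south-east: at 2.0 h add precatalyst, 100% of the amount charged, then wait 2.0 h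
- south-west: at 2.0 h take out 90% of the target then present, then wait 2.0 h

- what is taken out of target is counted as made
- additions bring no volume worth counting

* target, in percent of the starting material first charged, at 2.0 h
* what to do for the largest gain in target; "none" if nothing gains more than 2 percentage points (north-west / east / south / south-east / south-west / none)
* target present, with what was taken out counted in, in percent of the starting material first charged, after north-west
* target present, with what was taken out counted in, in percent of the starting material first charged, after south-west

The first instants are read from the midnight run, at its lower temperature. Over its first 1.33 min each catalyst charged makes 1.95 min⁻¹, slower than the 4.48 min⁻¹ between 4.00 min and 8.00 min, so the precatalyst seems to need a moment to wake. After that, the midnight readings rise along a nearly straight line while starting material falls to 69.0%.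

The middle is read from the dawn run: at 30.0 min, target and starting material add up to 99.2%, so no starting material is going astray, yet the pace is collapsing. The end is nearly flat, with target at 78.9%, 80.0% and 79.3% across the last readings. If each target takes one coupling partner, [coupling partner] still stands near 0.0482 M at the plateau, and starting material stands at 20.2%. Neither reagent is gone, so this reckoning takes the catalyst to have stopped, though no run excludes an equilibrium.

What then stays fixed is a total, not a rate. The dawn reading at 80.0 min gives 80.0 for the turnover budget, target made per catalyst charged before the catalyst stops, the usual turnover number. This reckoning expects 80.0% at 2.0 h and no gain from waiting, partner, heat or removal. A fresh equal dose brings a budget worth 80.0% of the charge, more than the starting material left, so it is expected to finish the flask.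

The forecast gives 80% at 2.0 h, 80.5% after north-west and 80.5% after south-west, and it names south-east as best, with target near 97%: “I expect more partner, heat, waiting or product removal to do nothing, because the catalyst is dead.”

The flask gives 79.9%, 79.9% after north-west and 79.9% after south-west. The best option is south-east, gaining 13 percentage points where 20% of the starting material stood, so the fresh dose does not finish the flask as reckoned here.

    starting material + free catalyst ⇌ catalyst intermediate A (K = 110 L mol⁻¹, k = 8.30 L mol⁻¹ s⁻¹, Ea = 41.0 kJ mol⁻¹, ΔH = −25.0 kJ mol⁻¹)
    catalyst intermediate B → spent catalyst (k = 0.00620 s⁻¹, Ea = 84.0 kJ mol⁻¹)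
    second substrate + free catalyst ⇌ catalyst intermediate B (K = 5.80 L mol⁻¹, k = 5.00 L mol⁻¹ s⁻¹, Ea = 61.0 kJ mol⁻¹, ΔH = 12.0 kJ mol⁻¹)
    coupling partner + catalyst intermediate A → free catalyst + target (k = 1.70 L mol⁻¹ s⁻¹, Ea = 40.0 kJ mol⁻¹)
    coupling partner + catalyst intermediate B → free catalyst + second product (k = 1.20 L mol⁻¹ s⁻¹, Ea = 44.0 kJ mol⁻¹)
    precatalyst → free catalyst (k = 0.0390 s⁻¹, Ea = 89.0 kJ mol⁻¹)
    (constants at 60 °C)

At 7.46 min, coupling partner goes into target 6.8 times as fast as into second product. At 120 min, catalyst intermediate B goes on to second product 7.0 times as fast as into spent catalyst, which by then holds 99.9% of the catalyst. The forecast's plateau moves with [second substrate]: the answer at 2.0 h has moved by 5 points at 0.114 M, and the neighbour flask with 0.16 M ends at 64.3%, a budget of 64.3 against the 80.0 read from the dawn run.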